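**Plan**
- Cuts, in retrosynthetic order: C12–C13 (the butenolide goes on last, by alkylation of a 3-(phenylsulfanyl)lactone and sulfoxide elimination); C17–Si with C9–H (the exocyclic alkene comes from a C8=C9 allylsilane); C5–C10 and C6–C7 together (retro-[4+2] of ring B, which opens ring A as well); C1–C10 (B-alkyl Suzuki–Miyaura coupling).
- Enabling feature: in ring B (C5–C6–C7–C8–C9–C10) the C8 methylene beside C9–H is the allylic transpose of a C8=C9 cyclohexene, and C5–C10 is the ring A/B fusion bond. A diene C7=C8–C9=C10 and an alkene C5=C6 joined by C1–C4 therefore fold into both rings at once.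
- Forward: (S)-malate gives the quaternary C4 ester carrying a vinyl sulfone (removable activator); tetronic acid gives a butenolide triflate; the two are coupled; the butenolide (a temporary ring that fixes the C9=C10 geometry) is opened to a 2-(silylmethyl)diene; the cycloaddition closes rings A and B; sulfone and silicon are removed; the side-chain butenolide is added last.
- Stereochemistry: C4 from the malate centre by two Fráter–Seebach alkylations; C5 and C10 from the cycloaddition under control of C4 and the diene geometry; C9 by axial protonation anti to C20.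

Key step: step 11

Remark: labdane numbering (C1–C20) is used for the ring system and its open-chain precursors, α/β refer to the usual drawing with C20 on the β face, and (tert-butyldiphenylsilyloxy)acetaldehyde is taken to be a catalogue compound.

**Route**

Step 1
Reactants: 1 dimethyl (S)-malate
Product: 2 dimethyl (2S,3R)-2-hydroxy-3-(prop-2-enyl)butanedioate
Conditions: LDA (2.2 equiv), THF, −78 to −20 °C; allyl bromide, −78 °C to rt
Reagents that add atoms: allyl bromide, C=CCBr
Why: Fráter–Seebach alkylation, in which the lithium alkoxide–enolate dianion reacts as a rigid chelate whose face anti to the C2 ester is open, so the allyl group should enter there and give the 2,3-anti (3R) diastereomer.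

Step 2
Reactants: 2 dimethyl (2S,3R)-2-hydroxy-3-(prop-2-enyl)butanedioate
Product: 3 dimethyl (2S,3S)-2-hydroxy-3-methyl-3-(prop-2-enyl)butanedioate
Conditions: LDA (2.3 equiv), THF/DMPU, −78 to 0 °C; MeI
Reagents that add atoms: iodomethane, CI
Why: a second Fráter–Seebach alkylation through the same chelated dianion should again deliver the electrophile anti to the C2 ester, so methyl takes the place the allyl group took in step 1 and the quaternary carbon (the later C4 with C18 and the C19 ester) is formed with S configuration.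

Step 3
Reactants: 3 dimethyl (2S,3S)-2-hydroxy-3-methyl-3-(prop-2-enyl)butanedioate
Product: 4 (2S,3S)-2-hydroxy-3-(methoxycarbonyl)-3-methylhex-5-enoic acid
Conditions: LiOH·H2O (1.1 equiv), THF/H2O, 0 °C; then 1 M HCl
Reagents that add atoms: lithium hydroxide, [Li+].[OH-]
Why: chemoselective saponification, since the unhindered α-hydroxy ester is hydrolysed far faster than the neopentyl-type ester on the quaternary carbon, and no stereocentre is touched.

Step 4
Reactants: 4 (2S,3S)-2-hydroxy-3-(methoxycarbonyl)-3-methylhex-5-enoic acid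
Product: 5 methyl (2S)-2-formyl-2-methylpent-4-enoate
Conditions: Pb(OAc)4 (1.1 equiv), CH2Cl2, 0 °C to rt
Reagents that add atoms: none
Why: lead tetraacetate oxidative decarboxylation of the α-hydroxy acid removes the carboxyl carbon and leaves C5 as the aldehyde, while the quaternary α-carbon cannot enolise and keeps its configuration.

Step 5
Reactants: 5 methyl (2S)-2-formyl-2-methylpent-4-enoate
Product: 6 methyl (2S)-2-methyl-2-[(E)-2-(phenylsulfonyl)ethenyl]pent-4-enoate
Conditions: (EtO)2P(O)CH2SO2Ph, NaH, THF, 0 °C to rt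
Reagents that add atoms: diethyl [(phenylsulfonyl)methyl]phosphonate, CCOP(=O)(CS(=O)(=O)c1ccccc1)OCC
Why: Horner–Wadsworth–Emmons olefination with the sulfonyl-stabilised phosphonate anion should give the E-vinyl sulfone (C5=C6) from the hindered aldehyde and installs the removable activating group of the dienophile.

Step 6
Reactants: 7 tetronic acid; 8 (tert-butyldiphenylsilyloxy)acetaldehyde
Product: 9 3-[2-(tert-butyldiphenylsilyloxy)ethyl]-4-hydroxyfuran-2(5H)-one
Conditions: Hantzsch ester (1.1 equiv), L-proline (20 mol %), CH2Cl2, rt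
Reagents that add atoms: none
Why: organocatalytic reductive alkylation (Knoevenagel condensation at C3 of the 1,3-dicarbonyl, then transfer hydrogenation of the alkylidene by the Hantzsch ester) should attach the C11–C12 chain at carbon and not at oxygen; no stereocentre is formed.

Step 7
Reactants: 9 3-[2-(tert-butyldiphenylsilyloxy)ethyl]-4-hydroxyfuran-2(5H)-one
Product: 10 4-[2-(tert-butyldiphenylsilyloxy)ethyl]-5-oxo-2,5-dihydrofuran-3-yl trifluoromethanesulfonate
Conditions: Tf2O, i-Pr2NEt, CH2Cl2, −78 °C
Reagents that add atoms: trifluoromethanesulfonic anhydride, O=S(=O)(OS(=O)(=O)C(F)(F)F)C(F)(F)F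
Why: O-triflation of the vinylogous acid gives the β-triflyloxy butenolide, an activated vinyl electrophile for cross-coupling.

Step 8
Reactants: 6 methyl (2S)-2-methyl-2-[(E)-2-(phenylsulfonyl)ethenyl]pent-4-enoate; 10 butenolide triflate
Product: 12 methyl (2S)-5-{4-[2-(tert-butyldiphenylsilyloxy)ethyl]-5-oxo-2,5-dihydrofuran-3-yl}-2-methyl-2-[(E)-2-(phenylsulfonyl)ethenyl]pentanoate, via B-alkyl-9-BBN adduct 11 (not isolated)
Conditions: 9-BBN (1.3 equiv), THF, 0 °C to rt; then 10, PdCl2(dppf) (5 mol %), AsPh3, K3PO4 (aq), DMF/THF, rt to 45 °C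
Reagents that add atoms: 9-borabicyclo[3.3.1]nonane, B1C2CCCC1CCC2 (retained only in 11)
Why: anti-Markovnikov hydroboration of the terminal allyl alkene (the electron-poor, β-branched vinyl sulfone is left alone) followed by B-alkyl Suzuki–Miyaura coupling with the vinyl triflate forms the C1–C10 bond, the remote C4 centre being unaffected.

Step 9
Reactants: 12 butenolide ester sulfone
Product: 14 methyl (2S,6Z)-7-[2-(tert-butyldiphenylsilyloxy)ethyl]-6-(hydroxymethyl)-2-methyl-2-[(E)-2-(phenylsulfonyl)ethenyl]-8-[(trimethylsilyl)methyl]nona-6,8-dienoate, via bis(silylmethyl) carbinol 13 (not isolated)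
Conditions: Me3SiCH2MgCl (3 equiv), CeCl3 (3 equiv), THF, −78 to 0 °C; then SiO2, CH2Cl2, rt
Reagents that add atoms: (trimethylsilyl)methylmagnesium chloride, C[Si](C)(C)C[Mg]Cl
Why: cerium-mediated double 1,2-addition to the lactone carbonyl (the cerium reagent suppresses γ-deprotonation and should spare the hindered C19 ester and the β-branched vinyl sulfone) followed by Peterson olefination of 13 gives the 2-(silylmethyl)diene, and the C9=C10 geometry with C20 cis to C8 is inherited from the ring.

Step 10
Reactants: 14 dienol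
Product: 15 methyl (2S,6Z)-6-(acetoxymethyl)-7-[2-(tert-butyldiphenylsilyloxy)ethyl]-2-methyl-2-[(E)-2-(phenylsulfonyl)ethenyl]-8-[(trimethylsilyl)methyl]nona-6,8-dienoate
Conditions: Ac2O, pyridine, DMAP (cat.), CH2Cl2, 0 °C
Reagents that add atoms: acetic anhydride, CC(=O)OC(C)=O
Why: acetylation of the primary allylic alcohol installs the C20 acetate of the target early, which also keeps the later 1,3-diaxial hydroxymethyl/ester pair from lactonising.

Step 11
Reactants: 15 triene acetate
Product: 16 methyl 20-acetoxy-12-(tert-butyldiphenylsilyloxy)-6α-(phenylsulfonyl)-17-(trimethylsilyl)-13,14,15,16-tetranorlabd-8-en-19-oate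
Conditions: toluene (0.005 M), BHT (cat.), K2CO3 (solid), sealed tube, 150–165 °C
Reagents that add atoms: none
Why: Thermal type 1 intramolecular Diels–Alder reaction in which the 2-(silylmethyl)diene C7=C8–C9=C10 and the sulfone-activated E-alkene C5=C6 combine in one concerted, asynchronous [4+2] step that forms C5–C10 and C6–C7; the closest known reaction type is the thermal cyclisation of 1-sulfonyl-1,7,9-decatrienes to octalins, with the vinyl sulfone serving as a removable alkene equivalent. Ring B is closed as the cyclohexene by the cycloaddition itself, and ring A (C10, C1–C5) is closed at the same time by the C5–C10 bond across the four-carbon tether in a chair-like, tether-exo (anti) arrangement. C10 and C5 should be set trans because the tether occupies the outer (E) position of C10 with C20 inside, so the anti mode puts C20 axial and H5 on the opposite face, whereas the syn (cis-fused) mode would force the fully substituted C9, not C20, into the position syn-axial to a C4 substituent. The absolute sense comes from the preformed C4 centre: the flat ester, not the methyl group, should take the pseudo-axial site next to the C20 acetoxymethyl group, which puts C19 and C20 on the same face as in the target, while C6 (sulfonyl trans to C4, from the E-alkene) is erased in step 12. The step needs periselectivity over [1,5]-hydrogen shift of the Z-allylic C20 hydrogens as well as anti and facial selectivity. The sulfone activation (lower temperature), the quaternary C4 (gem-disubstitution at the tether end and the syn-axial bias) and high dilution under acid-free conditions are meant to secure these.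

Step 12
Reactants: 16 cycloadduct
Product: 17 methyl 20-acetoxy-12-(tert-butyldiphenylsilyloxy)-17-(trimethylsilyl)-13,14,15,16-tetranorlabd-8-en-19-oate
Conditions: Na(Hg) (6 % Na), Na2HPO4, MeOH/THF, −20 °C
Reagents that add atoms: none
Why: reductive desulfonylation by electron transfer from sodium amalgam, buffered so that the neopentyl acetate should survive, replaces the C6 sulfonyl group by hydrogen and removes the helper together with the C6 stereocentre.

Step 13
Reactants: 17 allylsilane
Product: 18 methyl 20-acetoxy-12-(tert-butyldiphenylsilyloxy)-13,14,15,16-tetranorlabd-8(17)-en-19-oate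
Conditions: CF3CO2H (3 equiv), CH2Cl2, −40 to −20 °C; NaHCO3 quench
Reagents that add atoms: none
Why: protodesilylation of the allylsilane (SE2′), in which protonation at C9 gives the β-silyl cation at C8 and loss of silicon places the double bond at C8=C17; the proton should add axially on the α face, anti to the axial C20 group, which sets 9αH (9S).

Step 14
Reactants: 18 silyl ether
Product: 19 methyl 20-acetoxy-12-hydroxy-13,14,15,16-tetranorlabd-8(17)-en-19-oate
Conditions: Bu4NF, AcOH (1:1), THF, rt
Reagents that add atoms: none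
Why: fluoride cleavage of the silyl ether under acetic acid buffering frees the C12 hydroxyl without hydrolysis or migration of the acetate.

Step 15
Reactants: 19 alcohol
Product: 20 methyl 20-acetoxy-12-iodo-13,14,15,16-tetranorlabd-8(17)-en-19-oate
Conditions: I2, PPh3, imidazole, CH2Cl2, 0 °C to rt
Reagents that add atoms: iodine, [I][I]
Why: Appel-type iodination of the primary alcohol under imidazole buffering leaves the acid-sensitive exocyclic alkene and the esters untouched.

Step 16
Reactants: 21 α-bromo-γ-butyrolactone (racemic); 22 thiophenol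
Product: 23 3-(phenylsulfanyl)oxolan-2-one (racemic)
Conditions: Et3N, CH2Cl2, 0 °C to rt
Reagents that add atoms: none
Why: SN2 displacement of the α-bromide by thiolate gives the α-sulfanyl lactone, and racemic material suffices because this carbon becomes sp2 in step 18.

Step 17
Reactants: 20 iodide; 23 3-(phenylsulfanyl)oxolan-2-one
Product: 24 methyl 20-acetoxy-13-(phenylsulfanyl)labd-8(17)-en-16,15-olid-19-oate (both C13 epimers)
Conditions: 23 (1.5 equiv), LiHMDS (1.5 equiv), THF/HMPA, −78 to 0 °C; then 20, 0 °C to rt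
Reagents that add atoms: none
Why: SN2 alkylation of the sulfur-stabilised lithium lactone enolate by the primary iodide forms the C12–C13 bond, and the new C13 centre, formed as a mixture, is destroyed in step 18.

Step 18
Reactants: 24 sulfanyl lactone
Product: 26 methyl 20-acetoxylabda-8(17),13-dien-16,15-olid-19-oate (the target), via sulfoxide 25 (not isolated)
Conditions: mCPBA (1.05 equiv), NaHCO3, CH2Cl2, −78 to −20 °C; then toluene, 100 °C
Reagents that add atoms: 3-chloroperoxybenzoic acid, OOC(=O)c1cccc(Cl)c1 (oxygen retained only in 25)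
Why: sulfide-to-sulfoxide oxidation and thermal syn-elimination (sulfoxide pyrolysis) towards the ring C14 hydrogens should give the endocyclic α-substituted butenolide, the peracid being consumed by sulfur at low temperature before it can epoxidise the 1,1-disubstituted alkene.

**Compound list**

1 | dimethyl (S)-malate | COC(=O)C[C@H](O)C(=O)OC | starting material
2 | dimethyl (2S,3R)-2-hydroxy-3-(prop-2-enyl)butanedioate | C=CC[C@H]([C@H](O)C(=O)OC)C(=O)OC | intermediate
3 | dimethyl (2S,3S)-2-hydroxy-3-methyl-3-(prop-2-enyl)butanedioate | C=CC[C@]([C@H](O)C(=O)OC)(C)C(=O)OC | intermediate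
4 | (2S,3S)-2-hydroxy-3-(methoxycarbonyl)-3-methylhex-5-enoic acid | C=CC[C@]([C@H](O)C(=O)O)(C)C(=O)OC | intermediate
5 | methyl (2S)-2-formyl-2-methylpent-4-enoate | C=CC[C@](C=O)(C)C(=O)OC | intermediate
6 | methyl (2S)-2-methyl-2-[(E)-2-(phenylsulfonyl)ethenyl]pent-4-enoate | C=CC[C@](/C=C/S(=O)(=O)c1ccccc1)(C)C(=O)OC | intermediate
7 | tetronic acid (furan-2,4(3H,5H)-dione) | O=C1CC(=O)CO1 | starting material
8 | (tert-butyldiphenylsilyloxy)acetaldehyde | O=CCO[Si](c1ccccc1)(c1ccccc1)C(C)(C)C | starting material
9 | 3-[2-(tert-butyldiphenylsilyloxy)ethyl]-4-hydroxyfuran-2(5H)-one | O=C1OCC(O)=C1CCO[Si](c1ccccc1)(c1ccccc1)C(C)(C)C | intermediate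
10 | 4-[2-(tert-butyldiphenylsilyloxy)ethyl]-5-oxo-2,5-dihydrofuran-3-yl trifluoromethanesulfonate | O=C1OCC(OS(=O)(=O)C(F)(F)F)=C1CCO[Si](c1ccccc1)(c1ccccc1)C(C)(C)C | intermediate
11 | methyl (2S)-5-(9-borabicyclo[3.3.1]nonan-9-yl)-2-methyl-2-[(E)-2-(phenylsulfonyl)ethenyl]pentanoate | B1(CCC[C@](/C=C/S(=O)(=O)c2ccccc2)(C)C(=O)OC)C2CCCC1CCC2 | intermediate
12 | methyl (2S)-5-{4-[2-(tert-butyldiphenylsilyloxy)ethyl]-5-oxo-2,5-dihydrofuran-3-yl}-2-methyl-2-[(E)-2-(phenylsulfonyl)ethenyl]pentanoate | O=C1OCC(CCC[C@](/C=C/S(=O)(=O)c2ccccc2)(C)C(=O)OC)=C1CCO[Si](c1ccccc1)(c1ccccc1)C(C)(C)C | intermediate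
13 | methyl (2S,6Z)-7-[2-(tert-butyldiphenylsilyloxy)ethyl]-8-hydroxy-6-(hydroxymethyl)-2-methyl-2-[(E)-2-(phenylsulfonyl)ethenyl]-9-(trimethylsilyl)-8-[(trimethylsilyl)methyl]non-6-enoate (hydroxymethyl cis to the carbinol carbon) | C[Si](C)(C)CC(O)(C[Si](C)(C)C)/C(CCO[Si](c1ccccc1)(c1ccccc1)C(C)(C)C)=C(\CO)CCC[C@](/C=C/S(=O)(=O)c1ccccc1)(C)C(=O)OC | intermediate
14 | methyl (2S,6Z)-7-[2-(tert-butyldiphenylsilyloxy)ethyl]-6-(hydroxymethyl)-2-methyl-2-[(E)-2-(phenylsulfonyl)ethenyl]-8-[(trimethylsilyl)methyl]nona-6,8-dienoate (C20 hydroxymethyl cis to C8) | C=C(C[Si](C)(C)C)/C(CCO[Si](c1ccccc1)(c1ccccc1)C(C)(C)C)=C(\CO)CCC[C@](/C=C/S(=O)(=O)c1ccccc1)(C)C(=O)OC | intermediate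
15 | methyl (2S,6Z)-6-(acetoxymethyl)-7-[2-(tert-butyldiphenylsilyloxy)ethyl]-2-methyl-2-[(E)-2-(phenylsulfonyl)ethenyl]-8-[(trimethylsilyl)methyl]nona-6,8-dienoate | C=C(C[Si](C)(C)C)/C(CCO[Si](c1ccccc1)(c1ccccc1)C(C)(C)C)=C(\COC(C)=O)CCC[C@](/C=C/S(=O)(=O)c1ccccc1)(C)C(=O)OC | intermediate
16 | methyl 20-acetoxy-12-(tert-butyldiphenylsilyloxy)-6α-(phenylsulfonyl)-17-(trimethylsilyl)-13,14,15,16-tetranorlabd-8-en-19-oate (4S; 5αH; C19 ester and C20 both β) | C[Si](C)(C)CC=1C[C@H](S(=O)(=O)c3ccccc3)[C@@H]2[C@](COC(C)=O)(CCC[C@]2(C)C(=O)OC)C=1CCO[Si](c1ccccc1)(c1ccccc1)C(C)(C)C | intermediate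
17 | methyl 20-acetoxy-12-(tert-butyldiphenylsilyloxy)-17-(trimethylsilyl)-13,14,15,16-tetranorlabd-8-en-19-oate (4S; 5αH; C19 and C20 β) | C[Si](C)(C)CC=1CC[C@@H]2[C@](COC(C)=O)(CCC[C@]2(C)C(=O)OC)C=1CCO[Si](c1ccccc1)(c1ccccc1)C(C)(C)C | intermediate
18 | methyl 20-acetoxy-12-(tert-butyldiphenylsilyloxy)-13,14,15,16-tetranorlabd-8(17)-en-19-oate (4S; 5αH; 9αH; C19 and C20 β) | C=C1CC[C@@H]2[C@](COC(C)=O)(CCC[C@]2(C)C(=O)OC)[C@H]1CCO[Si](c1ccccc1)(c1ccccc1)C(C)(C)C | intermediate
19 | methyl 20-acetoxy-12-hydroxy-13,14,15,16-tetranorlabd-8(17)-en-19-oate (configuration as 18) | C=C1CC[C@@H]2[C@](COC(C)=O)(CCC[C@]2(C)C(=O)OC)[C@H]1CCO | intermediate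
20 | methyl 20-acetoxy-12-iodo-13,14,15,16-tetranorlabd-8(17)-en-19-oate (configuration as 18) | C=C1CC[C@@H]2[C@](COC(C)=O)(CCC[C@]2(C)C(=O)OC)[C@H]1CCI | intermediate
21 | α-bromo-γ-butyrolactone (3-bromooxolan-2-one, racemic) | O=C1OCCC1Br | starting material
22 | thiophenol | Sc1ccccc1 | starting material
23 | 3-(phenylsulfanyl)oxolan-2-one (racemic) | O=C1OCCC1Sc1ccccc1 | intermediate
24 | methyl 20-acetoxy-13-(phenylsulfanyl)labd-8(17)-en-16,15-olid-19-oate (ring stereocentres as 18; both C13 epimers) | C=C1CC[C@@H]2[C@](COC(C)=O)(CCC[C@]2(C)C(=O)OC)[C@H]1CCC1(Sc2ccccc2)CCOC1=O | intermediate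
25 | methyl 20-acetoxy-13-(phenylsulfinyl)labd-8(17)-en-16,15-olid-19-oate (ring stereocentres as 18; mixture at C13 and sulfur) | C=C1CC[C@@H]2[C@](COC(C)=O)(CCC[C@]2(C)C(=O)OC)[C@H]1CCC1(S(=O)c2ccccc2)CCOC1=O | intermediate
26 | methyl (4S,5R,9S,10S)-20-acetoxylabda-8(17),13-dien-16,15-olid-19-oate | C=C1CC[C@@H]2[C@](COC(C)=O)(CCC[C@]2(C)C(=O)OC)[C@H]1CCC1=CCOC1=O | target

**Step count**

Total: 18 steps. Longest linear sequence: 15 steps (steps 1–5, 8–15, 17 and 18).

**Steps most likely to fail, with fallbacks**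

Step 11. The cycloaddition may be too slow below the temperature at which [1,5]-hydrogen shift consumes the Z-substituted diene. The C4 centre may also discriminate its methyl and ester groups poorly, so that the wrong diene face or the syn (cis-fused) mode competes. The fallback sets out from dienol 14, leaves out step 10 and comes back at 16. The dienol is converted into its magnesium alkoxide (MeMgBr, toluene) and heated (110–140 °C). Binding of the alkoxide to the C19 ester carbonyl makes a temporary chelate ring that pre-folds the tether and holds the ester on the C20 face. The adduct alkoxide should then close on to the ester to give the bridged lactone 12-(tert-butyldiphenylsilyloxy)-6α-(phenylsulfonyl)-17-(trimethylsilyl)-13,14,15,16-tetranorlabd-8-en-19,20-olide F1. Opening of the lactone with LiOH (THF/H2O) and alkylation of the carboxylate with MeI (DMF) give methyl 12-(tert-butyldiphenylsilyloxy)-20-hydroxy-6α-(phenylsulfonyl)-17-(trimethylsilyl)-13,14,15,16-tetranorlabd-8-en-19-oate F2. Immediate acetylation (Ac2O, pyridine, DMAP) returns to 16.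

Step 9. The organometallic may deprotonate the butenolide at its γ-position, stop after one addition, or attack the C19 ester or the vinyl sulfone; the cis-ene-diol may also cyclise to a dihydrofuran during the elimination. The fallback opens the ring before the fragments are joined; it sets out from triflate 10 and comes back at 14.
- Palladium-catalysed stannylation (Me3SnSnMe3, Pd(PPh3)4, LiCl, dioxane, 80 °C) gives 3-[2-(tert-butyldiphenylsilyloxy)ethyl]-4-(trimethylstannyl)furan-2(5H)-one F3.
- The same cerium-mediated double addition of Me3SiCH2MgCl, now with no ester or sulfone present so that excess reagent can be used, gives (2E)-3-[2-(tert-butyldiphenylsilyloxy)ethyl]-4-[(trimethylsilyl)methyl]-5-(trimethylsilyl)-2-(trimethylstannyl)pent-2-ene-1,4-diol F4.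
- Peterson elimination on silica gives (2E)-3-[2-(tert-butyldiphenylsilyloxy)ethyl]-4-[(trimethylsilyl)methyl]-2-(trimethylstannyl)penta-2,4-dien-1-ol F5.
- Iododestannylation (I2, CH2Cl2, −78 °C) gives (2E)-3-[2-(tert-butyldiphenylsilyloxy)ethyl]-2-iodo-4-[(trimethylsilyl)methyl]penta-2,4-dien-1-ol F6.
- B-alkyl Suzuki–Miyaura coupling of F6 with borane 11, made from 6 and 9-BBN (PdCl2(dppf), AsPh3, K3PO4, DMF/THF/H2O), returns to 14.

Step 13. Protonation may occur on the wrong face of C9, or the acid may move the exocyclic double bond into the ring. The fallback replaces kinetic protonation by thermodynamic control through the C8 ketone; it sets out from 18 as obtained (whatever its composition at C9) and comes back at 18. Ozonolysis (O3, CH2Cl2/MeOH, −78 °C; Me2S) gives methyl 20-acetoxy-12-(tert-butyldiphenylsilyloxy)-8-oxo-13,14,15,16,17-pentanorlabdan-19-oate F7. DBU in toluene equilibrates C9 to the equatorial side chain (9αH). Takai–Lombardo methylenation (CH2Br2, Zn, TiCl4, THF/CH2Cl2), which is non-basic and selective for ketones over esters, restores the C8 methylene and returns to 18.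

Further compounds
F1 | step 11 | 12-(tert-butyldiphenylsilyloxy)-6α-(phenylsulfonyl)-17-(trimethylsilyl)-13,14,15,16-tetranorlabd-8-en-19,20-olide | C[Si](C)(C)CC=1C[C@H](S(=O)(=O)c3ccccc3)[C@@H]2[C@](CO4)(CCC[C@]2(C)C4=O)C=1CCO[Si](c1ccccc1)(c1ccccc1)C(C)(C)C
F2 | step 11 | methyl 12-(tert-butyldiphenylsilyloxy)-20-hydroxy-6α-(phenylsulfonyl)-17-(trimethylsilyl)-13,14,15,16-tetranorlabd-8-en-19-oate | C[Si](C)(C)CC=1C[C@H](S(=O)(=O)c3ccccc3)[C@@H]2[C@](CO)(CCC[C@]2(C)C(=O)OC)C=1CCO[Si](c1ccccc1)(c1ccccc1)C(C)(C)C
F3 | step 9 | 3-[2-(tert-butyldiphenylsilyloxy)ethyl]-4-(trimethylstannyl)furan-2(5H)-one | O=C1OCC([Sn](C)(C)C)=C1CCO[Si](c1ccccc1)(c1ccccc1)C(C)(C)C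
F4 | step 9 | (2E)-3-[2-(tert-butyldiphenylsilyloxy)ethyl]-4-[(trimethylsilyl)methyl]-5-(trimethylsilyl)-2-(trimethylstannyl)pent-2-ene-1,4-diol | C[Si](C)(C)CC(O)(C[Si](C)(C)C)/C(CCO[Si](c1ccccc1)(c1ccccc1)C(C)(C)C)=C(\CO)[Sn](C)(C)C
F5 | step 9 | (2E)-3-[2-(tert-butyldiphenylsilyloxy)ethyl]-4-[(trimethylsilyl)methyl]-2-(trimethylstannyl)penta-2,4-dien-1-ol | C=C(C[Si](C)(C)C)/C(CCO[Si](c1ccccc1)(c1ccccc1)C(C)(C)C)=C(\CO)[Sn](C)(C)C
F6 | step 9 | (2E)-3-[2-(tert-butyldiphenylsilyloxy)ethyl]-2-iodo-4-[(trimethylsilyl)methyl]penta-2,4-dien-1-ol | C=C(C[Si](C)(C)C)/C(CCO[Si](c1ccccc1)(c1ccccc1)C(C)(C)C)=C(\CO)I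
F7 | step 13 | methyl 20-acetoxy-12-(tert-butyldiphenylsilyloxy)-8-oxo-13,14,15,16,17-pentanorlabdan-19-oate (9αH) | O=C1CC[C@@H]2[C@](COC(C)=O)(CCC[C@]2(C)C(=O)OC)[C@H]1CCO[Si](c1ccccc1)(c1ccccc1)C(C)(C)C
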